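**Retrosynthetic overview**

- Ring A is a hexasubstituted benzene whose carbons are called here positions 1 (butanoyl), 2 (OH), 3 (CH3), 4 (OCH3), 5 (CH2 bridge) and 6 (OH) of ring A. The bridge joins position 1 of the enolised trione ring B, which carries a gem-dimethyl group at its position 3 and an acetyl group at its position 5.
- The strategy rests on the alternation of the ring A oxygens (positions 2, 4, 6) with carbon substituents. Positions 6-1-2-3 come from a 3-alkoxy-2-methylcyclobutenone, whose carbonyl carbon becomes position 6. Positions 4-5 come from a methoxyalkyne that already carries the bridge carbon.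
- Disconnections, last to first: the bond from ring B position 1 to the bridge CH2 (benzylic alcohol plus acetylfilicinic acid, acid catalysis); the bond from ring A position 1 to the butanoyl carbonyl (bromine–lithium exchange, Weinreb amide); ring A itself by cyclobutenone–alkoxyalkyne benzannulation.
- Ring order: the four-membered ring made in step 1 is consumed to build ring A in step 5. Ring B is made from 2',4',6'-trihydroxyacetophenone by dearomatising double C-methylation (step 10) and attached in step 11.
- The three ring A oxygens are differentiated from the start (position 6 free OH, position 2 benzyl ether, position 4 methyl ether). The cycloadduct of methylketene and ethoxyethyne carries its methyl on the sp3 carbon, so step 2 moves it onto the enone α-carbon by acid equilibration during the benzyl exchange.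

Key step: step 5

Assumption: ring B is an enolised β-triketone that equilibrates among tautomers; every ring B compound is drawn in the tautomer of the target SMILES, and the target has no stereocentre.

**Route**

Step 1
Reactants: 1 propanoyl chloride; 2 ethoxyethyne
Product: 4 3-ethoxy-4-methylcyclobut-2-en-1-one (racemic), via methylketene 3 (not isolated)
Conditions: Et3N, Et2O, 0 °C → rt (1 added slowly to excess 2 and Et3N)
Reagents that add atoms: none
Why: Dehydrochlorination of 1 gives methylketene 3, which is trapped in the known ketene–ynol ether (2+2) cycloaddition with the nucleophilic CH terminus of 2 bonding to the ketene carbonyl carbon; the methyl therefore sits on the sp3 ring carbon as a racemic centre that step 2 removes.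

Step 2
Reactants: 4 3-ethoxy-4-methylcyclobut-2-en-1-one
Product: 5 3-(benzyloxy)-2-methylcyclobut-2-en-1-one
Conditions: BnOH (3 equiv), TsOH·H2O (5 mol %), PhMe, 40 °C, 150 mbar (EtOH distilled off)
Reagents that add atoms: benzyl alcohol, OCc1ccccc1
Why: Acid-catalysed transetherification of the vinylogous ester runs through a 3,3-dialkoxycyclobutanone that can lose alcohol toward either α-carbon, so alkoxy exchange and double-bond equilibration occur together and thermodynamic control should favour the more substituted enol ether with the methyl on the enone α-carbon.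

Step 3
Reactants: 6 2-chloro-1,1-dimethoxyethane
Product: 8 3-methoxyprop-2-yn-1-ol, via lithium methoxyacetylide 7 (not isolated)
Conditions: LiNEt2 (3.1 equiv), THF, 0 °C; then (CH2O)n, −78 °C → rt; H2O, NaHCO3 work-up
Reagents that add atoms: paraformaldehyde (formaldehyde unit), C=O
Why: Base-induced loss of methanol and then of HCl followed by deprotonation is the known in situ entry to a lithium alkoxyacetylide, which adds to formaldehyde as an alkynyllithium; the base-only work-up avoids Meyer–Schuster-type rearrangement of the acid-labile hydroxy ynol ether.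

Step 4
Reactants: 8 3-methoxyprop-2-yn-1-ol
Product: 9 tert-butyl[(3-methoxyprop-2-yn-1-yl)oxy]dimethylsilane
Conditions: TBSCl, imidazole, CH2Cl2, 0 °C → rt
Reagents that add atoms: tert-butyldimethylsilyl chloride, CC(C)(C)[Si](C)(C)Cl
Why: Standard silylation of a primary alcohol, with imidazole keeping the ynol ether away from acid.

Step 5
Reactants: 5 3-(benzyloxy)-2-methylcyclobut-2-en-1-one; 9 tert-butyl[(3-methoxyprop-2-yn-1-yl)oxy]dimethylsilane
Product: 14 5-(benzyloxy)-2-{[(tert-butyldimethylsilyl)oxy]methyl}-3-methoxy-4-methylphenol, via vinylketene 10 (not isolated), via vinylcyclobutenone 11 (not isolated), via dienylketene 12 (not isolated), via cyclohexadienone 13 (not isolated)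
Conditions: 5 added slowly to 9 (1.5 equiv), PhMe, sealed tube, 110 °C, then 130 °C
Reagents that add atoms: none
Why: Heat opens 5 by a four-electron electrocyclic reaction to the (1-benzyloxyvinyl)ketene 10, whose ketene C=C adds the ynol ether 9 in a (2+2) cycloaddition that forms the ring A bonds between positions 5 and 6 and between positions 3 and 4 and gives vinylcyclobutenone 11; a second four-electron opening gives dienylketene 12, a thermally allowed disrotatory 6π electrocyclisation forms the bond between positions 1 and 6 and closes ring A as dienone 13, and tautomerisation gives phenol 14. The closest known reaction is the Danheiser benzannulation of cyclobutenones with alkoxyalkynes, used here with a 3-alkoxycyclobutenone, which is the less explored end of its scope and may need the higher temperature. The one selectivity required is the orientation of the (2+2) step, and the polarisation of 9 secures it: the alkyne carbon β to the methoxy oxygen (the one bearing CH2OSi) is the nucleophilic terminus and bonds to the ketene carbonyl carbon, so OCH3 falls at position 4 next to the methyl at position 3 and the CH2OSi arm at position 5 next to the new hydroxyl at position 6. No stereocentre is created, because the quaternary carbon of 11 becomes sp2 on ring opening, and the opening of 11 is reversible, so material that opens with the unproductive sense of rotation re-closes and drains through 12. A methoxyalkyne has no β-hydrogen for the retro-ene fragmentation that limits ethoxyalkynes on heating, and slow addition of 5 to excess 9 keeps ketene 10 from dimerising or acylating the product phenol.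

Step 6
Reactants: 14 5-(benzyloxy)-2-{[(tert-butyldimethylsilyl)oxy]methyl}-3-methoxy-4-methylphenol
Product: 15 {[4,6-bis(benzyloxy)-2-methoxy-3-methylphenyl]methoxy}(tert-butyl)dimethylsilane
Conditions: BnBr, K2CO3, DMF, rt
Reagents that add atoms: benzyl bromide, BrCc1ccccc1
Why: Williamson etherification of the phenol at position 6 of ring A, which also blocks later cyclisation of this oxygen onto ring B.

Step 7
Reactants: 15 {[4,6-bis(benzyloxy)-2-methoxy-3-methylphenyl]methoxy}(tert-butyl)dimethylsilane
Product: 16 {[2,4-bis(benzyloxy)-3-bromo-6-methoxy-5-methylphenyl]methoxy}(tert-butyl)dimethylsilane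
Conditions: NBS, NaHCO3, MeCN, 0 °C, dark
Reagents that add atoms: N-bromosuccinimide, O=C1CCC(=O)N1Br
Why: Electrophilic aromatic bromination at position 1 of ring A, the only unsubstituted ring carbon and activated by two ortho oxygens and one para oxygen; the bromide allows metalation by exchange, which avoids a directed deprotonation that could metalate the benzylic positions of the benzyl ethers.

Step 8
Reactants: 16 {[2,4-bis(benzyloxy)-3-bromo-6-methoxy-5-methylphenyl]methoxy}(tert-butyl)dimethylsilane; 17 N-methoxy-N-methylbutanamide
Product: 19 1-[2,6-bis(benzyloxy)-3-{[(tert-butyldimethylsilyl)oxy]methyl}-4-methoxy-5-methylphenyl]butan-1-one, via aryllithium 18 (not isolated)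
Conditions: n-BuLi, THF, −78 °C; then 17, −78 → 0 °C; H2O
Reagents that add atoms: none
Why: Bromine–lithium exchange at −78 °C is faster than any deprotonation, and the Weinreb ketone synthesis stops at the chelated tetrahedral adduct until work-up, so the aryllithium is acylated once and no tertiary alcohol forms.

Step 9
Reactants: 19 1-[2,6-bis(benzyloxy)-3-{[(tert-butyldimethylsilyl)oxy]methyl}-4-methoxy-5-methylphenyl]butan-1-one
Product: 20 1-[2,6-bis(benzyloxy)-3-(hydroxymethyl)-4-methoxy-5-methylphenyl]butan-1-one
Conditions: Bu4NF, THF, 0 °C
Reagents that add atoms: none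
Why: Fluoride-induced desilylation under non-acidic conditions, which leaves the easily ionised trialkoxybenzyl alcohol intact.

Step 10
Reactants: 21 2',4',6'-trihydroxyacetophenone
Product: 22 2-acetyl-3,5-dihydroxy-4,4-dimethylcyclohexa-2,5-dien-1-one (acetylfilicinic acid)
Conditions: NaOMe (3 equiv), MeI (2.2 equiv), MeOH, 0 °C → rt; then 1 M HCl
Reagents that add atoms: iodomethane, CI
Why: Dearomatising double C-methylation of the acylphloroglucinol polyanion at one ring carbon is the known route to acylfilicinic acids, and limiting the iodomethane leaves the other ring CH, the future position 1 of ring B, free.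

Step 11
Reactants: 20 1-[2,6-bis(benzyloxy)-3-(hydroxymethyl)-4-methoxy-5-methylphenyl]butan-1-one; 22 2-acetyl-3,5-dihydroxy-4,4-dimethylcyclohexa-2,5-dien-1-one
Product: 23 2-acetyl-6-{[2,4-bis(benzyloxy)-3-butanoyl-6-methoxy-5-methylphenyl]methyl}-3,5-dihydroxy-4,4-dimethylcyclohexa-2,5-dien-1-one
Conditions: 22 (1.5 equiv), TsOH·H2O (10 mol %), 4 Å molecular sieves, CH2Cl2, 0 °C → rt
Reagents that add atoms: none
Why: Acid-catalysed dehydrative C-benzylation of a cyclic β-dicarbonyl compound (Friedel–Crafts-type alkylation through a benzylic cation): the benzylic alcohol flanked by two ortho oxygens and one para oxygen ionises readily, position 1 of ring B is the only enolic CH of 22, ring A has no free position for self-condensation, and any O-benzylated enol ether re-ionises under the acid and is funnelled to the C–C bonded product.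

Step 12
Reactants: 23 2-acetyl-6-{[2,4-bis(benzyloxy)-3-butanoyl-6-methoxy-5-methylphenyl]methyl}-3,5-dihydroxy-4,4-dimethylcyclohexa-2,5-dien-1-one
Product: 24 2-acetyl-6-[(3-butanoyl-2,4-dihydroxy-6-methoxy-5-methylphenyl)methyl]-3,5-dihydroxy-4,4-dimethylcyclohexa-2,5-dien-1-one (CNP0414731.0)
Conditions: H2 (1 atm), Pd/C (10 wt % palladium on carbon), EtOAc, rt
Reagents that add atoms: none
Why: Catalytic hydrogenolysis removes both aryl benzyl ethers under neutral conditions, under which the hindered aryl ketone, the enolised triketone and the C–C bonded methylene bridge should not be reduced.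

**Compound list**

1 | propanoyl chloride | CCC(=O)Cl | starting material
2 | ethoxyethyne (ethoxyacetylene) | CCOC#C | starting material
3 | methylketene (prop-1-en-1-one) | CC=C=O | intermediate (not isolated)
4 | 3-ethoxy-4-methylcyclobut-2-en-1-one (racemic) | CCOC1=CC(=O)C1C | intermediate
5 | 3-(benzyloxy)-2-methylcyclobut-2-en-1-one | CC1=C(OCc2ccccc2)CC1=O | intermediate
6 | 2-chloro-1,1-dimethoxyethane (chloroacetaldehyde dimethyl acetal) | COC(CCl)OC | starting material
7 | lithium methoxyacetylide | COC#C[Li] | intermediate (not isolated)
8 | 3-methoxyprop-2-yn-1-ol | COC#CCO | intermediate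
9 | tert-butyl[(3-methoxyprop-2-yn-1-yl)oxy]dimethylsilane | COC#CCO[Si](C)(C)C(C)(C)C | intermediate
10 | 3-(benzyloxy)-2-methylbuta-1,3-dien-1-one (vinylketene) | O=C=C(C)C(=C)OCc1ccccc1 | intermediate (not isolated)
11 | 4-[1-(benzyloxy)ethenyl]-2-{[(tert-butyldimethylsilyl)oxy]methyl}-3-methoxy-4-methylcyclobut-2-en-1-one (racemic) | COC1=C(CO[Si](C)(C)C(C)(C)C)C(=O)C1(C)C(=C)OCc1ccccc1 | intermediate (not isolated)
12 | (3E)-5-(benzyloxy)-2-{[(tert-butyldimethylsilyl)oxy]methyl}-3-methoxy-4-methylhexa-1,3,5-trien-1-one (dienylketene) | O=C=C(CO[Si](C)(C)C(C)(C)C)/C(OC)=C(C)\C(=C)OCc1ccccc1 | intermediate (not isolated)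
13 | 5-(benzyloxy)-2-{[(tert-butyldimethylsilyl)oxy]methyl}-3-methoxy-4-methylcyclohexa-2,4-dien-1-one | O=C1CC(OCc2ccccc2)=C(C)C(OC)=C1CO[Si](C)(C)C(C)(C)C | intermediate (not isolated)
14 | 5-(benzyloxy)-2-{[(tert-butyldimethylsilyl)oxy]methyl}-3-methoxy-4-methylphenol | Oc1cc(OCc2ccccc2)c(C)c(OC)c1CO[Si](C)(C)C(C)(C)C | intermediate
15 | {[4,6-bis(benzyloxy)-2-methoxy-3-methylphenyl]methoxy}(tert-butyl)dimethylsilane | COc1c(C)c(OCc2ccccc2)cc(OCc2ccccc2)c1CO[Si](C)(C)C(C)(C)C | intermediate
16 | {[2,4-bis(benzyloxy)-3-bromo-6-methoxy-5-methylphenyl]methoxy}(tert-butyl)dimethylsilane | COc1c(C)c(OCc2ccccc2)c(Br)c(OCc2ccccc2)c1CO[Si](C)(C)C(C)(C)C | intermediate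
17 | N-methoxy-N-methylbutanamide | CCCC(=O)N(C)OC | starting material
18 | {2,6-bis(benzyloxy)-3-{[(tert-butyldimethylsilyl)oxy]methyl}-4-methoxy-5-methylphenyl}lithium | COc1c(C)c(OCc2ccccc2)c([Li])c(OCc2ccccc2)c1CO[Si](C)(C)C(C)(C)C | intermediate (not isolated)
19 | 1-[2,6-bis(benzyloxy)-3-{[(tert-butyldimethylsilyl)oxy]methyl}-4-methoxy-5-methylphenyl]butan-1-one | CCCC(=O)c1c(OCc2ccccc2)c(C)c(OC)c(CO[Si](C)(C)C(C)(C)C)c1OCc1ccccc1 | intermediate
20 | 1-[2,6-bis(benzyloxy)-3-(hydroxymethyl)-4-methoxy-5-methylphenyl]butan-1-one | CCCC(=O)c1c(OCc2ccccc2)c(C)c(OC)c(CO)c1OCc1ccccc1 | intermediate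
21 | 2',4',6'-trihydroxyacetophenone | CC(=O)c1c(O)cc(O)cc1O | starting material
22 | 2-acetyl-3,5-dihydroxy-4,4-dimethylcyclohexa-2,5-dien-1-one (acetylfilicinic acid) | CC(=O)C1=C(O)C(C)(C)C(O)=CC1=O | intermediate
23 | 2-acetyl-6-{[2,4-bis(benzyloxy)-3-butanoyl-6-methoxy-5-methylphenyl]methyl}-3,5-dihydroxy-4,4-dimethylcyclohexa-2,5-dien-1-one | CCCC(=O)c1c(OCc2ccccc2)c(C)c(OC)c(CC2=C(O)C(C)(C)C(O)=C(C(C)=O)C2=O)c1OCc1ccccc1 | intermediate
24 | 2-acetyl-6-[(3-butanoyl-2,4-dihydroxy-6-methoxy-5-methylphenyl)methyl]-3,5-dihydroxy-4,4-dimethylcyclohexa-2,5-dien-1-one | CCCC(=O)c1c(O)c(C)c(OC)c(CC2=C(O)C(C)(C)C(O)=C(C(C)=O)C2=O)c1O | target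

**Step count**

Total: 12 steps. Longest linear sequence: 9 steps (1, 2, 5, 6, 7, 8, 9, 11, 12).

**Steps most likely to fail**

Step 5 (benzannulation). The electrocyclic opening of a vinylogous-ester cyclobutenone may need a temperature at which ketene oligomerisation and decomposition of the ynol ether outrun the (2+2) cycloaddition. The fallback builds ring A by classical substitution of a preformed methylphloroglucinol. It sets out from no numbered compound of the route but from commercial 2,4,6-trihydroxy-3-methylbenzaldehyde F1, and it comes back to the route at 15. Benzylation (BnBr 2.1 equiv, K2CO3, acetone, rt) should alkylate the hydroxyl para to the formyl group and the unhindered ortho hydroxyl. The hindered hydroxyl between formyl and methyl should stay held in its hydrogen bond to the carbonyl, which should give 4,6-bis(benzyloxy)-2-hydroxy-3-methylbenzaldehyde F2. Methylation of the remaining hydroxyl (MeI, K2CO3, DMF, 50 °C) should give 4,6-bis(benzyloxy)-2-methoxy-3-methylbenzaldehyde F3. Reduction (NaBH4, MeOH–THF, 0 °C) should give [4,6-bis(benzyloxy)-2-methoxy-3-methylphenyl]methanol F4, and silylation (TBSCl, imidazole, CH2Cl2) should give 15.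

Step 11 (bridge formation). Ionisation of the benzylic alcohol may be followed by O-alkylation of the enol that does not funnel to carbon, by a second alkylation at the same ring B carbon, or by acid-induced loss of a benzyl ether. The fallback reverses the oxidation level of the bridge carbon; it sets out from 20 and comes back at 23. Oxidation of 20 (MnO2, CH2Cl2, rt) should give 2,4-bis(benzyloxy)-3-butanoyl-6-methoxy-5-methylbenzaldehyde F5. A three-component reductive alkylation with 22 (Hantzsch ester, L-proline 20 mol %, CH2Cl2, rt) should then proceed by Knoevenagel condensation to 2-acetyl-6-{[2,4-bis(benzyloxy)-3-butanoyl-6-methoxy-5-methylphenyl]methylidene}-3-hydroxy-4,4-dimethylcyclohex-2-ene-1,5-dione F6 (not isolated, alkene geometry not defined), which is reduced in the flask by hydride transfer to 23.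

Step 2 (benzyl exchange and double-bond shift). Alkoxy exchange may stay incomplete, the double-bond equilibrium may not lie far enough on the side of the methyl-substituted enone, or the alcohol may cleave the strained ring at the carbonyl under acid. The fallback separates the two events and avoids acid in the benzylation; it sets out from 4 and comes back at 5. Hydrolysis of 4 (1 M HCl, THF, 0 °C) should give the symmetrical 2-methylcyclobutane-1,3-dione, isolated as its enol 3-hydroxy-2-methylcyclobut-2-en-1-one F7. Mitsunobu O-benzylation of this vinylogous acid (BnOH, PPh3, DIAD, THF, 0 °C) should give 5, since alkylation of either oxygen of the delocalised anion leads to the same product.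

**Further compounds**

F1 | step 5 | 2,4,6-trihydroxy-3-methylbenzaldehyde | Cc1c(O)cc(O)c(C=O)c1O
F2 | step 5 | 4,6-bis(benzyloxy)-2-hydroxy-3-methylbenzaldehyde | Cc1c(OCc2ccccc2)cc(OCc2ccccc2)c(C=O)c1O
F3 | step 5 | 4,6-bis(benzyloxy)-2-methoxy-3-methylbenzaldehyde | COc1c(C)c(OCc2ccccc2)cc(OCc2ccccc2)c1C=O
F4 | step 5 | [4,6-bis(benzyloxy)-2-methoxy-3-methylphenyl]methanol | COc1c(C)c(OCc2ccccc2)cc(OCc2ccccc2)c1CO
F5 | step 11 | 2,4-bis(benzyloxy)-3-butanoyl-6-methoxy-5-methylbenzaldehyde | CCCC(=O)c1c(OCc2ccccc2)c(C)c(OC)c(C=O)c1OCc1ccccc1
F6 | step 11 | 2-acetyl-6-{[2,4-bis(benzyloxy)-3-butanoyl-6-methoxy-5-methylphenyl]methylidene}-3-hydroxy-4,4-dimethylcyclohex-2-ene-1,5-dione | CCCC(=O)c1c(OCc2ccccc2)c(C)c(OC)c(C=C2C(=O)C(C)(C)C(O)=C(C(C)=O)C2=O)c1OCc1ccccc1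
F7 | step 2 | 3-hydroxy-2-methylcyclobut-2-en-1-one | CC1=C(O)CC1=O
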